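**Plan**
- Retrosynthesis: the O–benzyl and O–methyl bonds are cut first, then C5′–Br of the anisole ring (ring A). Next come the two ring bonds C2′–C3′ and C3′–C4′, which removes C3′ with its bromine as CBr2 and contracts ring A to a 2-silyloxy-3-aryloxycyclopentadiene.
- This cut is open because C3′ is a C–Br carbon lying between the oxygen-bearing C2′ and C4′–H, the pattern a CBr2 unit leaves on insertion into the C=C bond of a silyl enol ether.
- The diene goes back to a 2-aryloxycyclopentenone, cut at its enol ether C–O bond into 2,3-epoxycyclopentanone and a tribromophenol (ring B). That phenol comes from 3-bromosalicylaldehyde by benzylation, Baeyer–Villiger oxidation and dibromination.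
- Forward: ring B is bought as an arene and dressed; the five carbons of cyclopentenone are joined to it through oxygen; ring A becomes six-membered and aromatic only in the carbene step; para-bromination, O-methylation and debenzylation finish.
- Stereochemistry: the target has no stereocentre; those of the epoxide, the hydroxy ketone and the cyclopropane are transient, racemic and erased.

Key step: step 7

Remark on the chemistry: ring A carries primed locants (C1′ bears the ether oxygen, C2′ the methoxy group). The dienol ether is carried as its tert-butyldimethylsilyl ether for robustness towards alkoxide. SMILES of racemic intermediates show relative configuration only.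

**Route**

Step 1
Reactants: 1 3-bromo-2-hydroxybenzaldehyde
Product: 2 2-(benzyloxy)-3-bromobenzaldehyde
Conditions: BnBr, K2CO3, DMF, rt
Reagents that add atoms: benzyl bromide, BrCc1ccccc1
Why: Williamson etherification, in which the phenoxide formed by K2CO3 displaces bromide from benzyl bromide (SN2), installs an ether that should survive the peracid, NBS, silyl triflate, alkoxide and carbene conditions ahead.

Step 2
Reactants: 2 2-(benzyloxy)-3-bromobenzaldehyde
Product: 4 2-(benzyloxy)-3-bromophenol, via aryl formate 3 (not isolated)
Conditions: mCPBA, CH2Cl2, rt; aq. NaHCO3 wash; then K2CO3 (cat.), MeOH, rt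
Reagents that add atoms: meta-chloroperoxybenzoic acid (mCPBA), O=C(OO)c1cccc(Cl)c1
Why: Baeyer–Villiger oxidation, in which the aryl group activated by its ortho alkoxy substituent migrates to oxygen in the Criegee adduct in preference to hydride, followed by base-catalysed methanolysis of the formate.

Step 3
Reactants: 4 2-(benzyloxy)-3-bromophenol
Product: 6 2-(benzyloxy)-3,4,6-tribromophenol, via para-brominated phenol 5 (not isolated)
Conditions: NBS (2.1 equiv), MeCN, 0 °C → rt
Reagents that add atoms: N-bromosuccinimide (NBS), O=C1CCC(=O)N1Br
Why: Electrophilic aromatic bromination directed by the free hydroxyl, the strongest donor, to its open para (C4) and ortho (C6) positions, both also favoured by the C3 bromine, so that two equivalents should stop at the tribromide.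

Step 4
Reactants: 7 cyclopent-2-en-1-one
Product: 8 2,3-epoxycyclopentan-1-one (racemic)
Conditions: 30% aq. H2O2, NaOH (cat.), MeOH, 0 °C
Reagents that add atoms: hydrogen peroxide, OO
Why: Weitz–Scheffer nucleophilic epoxidation (conjugate addition of hydroperoxide, then closure of the enolate onto oxygen) gives the necessarily cis-fused, racemic epoxy ketone whose two stereocentres are erased in step 5.

Step 5
Reactants: 6 2-(benzyloxy)-3,4,6-tribromophenol; 8 2,3-epoxycyclopentan-1-one
Product: 10 2-[2-(benzyloxy)-3,4,6-tribromophenoxy]cyclopent-2-en-1-one, via trans-hydroxy ketone 9 (not isolated)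
Conditions: Cs2CO3 (0.2 equiv), DMF, 50 °C
Reagents that add atoms: none
Why: Opening of an α,β-epoxy ketone by a phenoxide at the carbonyl-activated α-carbon (SN2 with inversion, hence trans-9) and E1cB loss of water is a known entry to 2-aryloxy enones, and the weakly basic tribromophenoxide should leave the epoxy ketone otherwise intact.

Step 6
Reactants: 10 2-[2-(benzyloxy)-3,4,6-tribromophenoxy]cyclopent-2-en-1-one
Product: 11 3-[2-(benzyloxy)-3,4,6-tribromophenoxy]-2-(tert-butyldimethylsilyloxy)cyclopenta-1,3-diene
Conditions: TBSOTf, Et3N, CH2Cl2, −78 → 0 °C; cold aq. NaHCO3; used at once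
Reagents that add atoms: tert-butyldimethylsilyl trifluoromethanesulfonate (TBSOTf), CC(C)(C)[Si](C)(C)OS(=O)(=O)C(F)(F)F
Why: Soft enolisation, in which O-silylation of the enone is followed by removal of the α′ proton (C5) by triethylamine, is the standard route from cyclic enones to cross-conjugated 2-silyloxy dienes and avoids an amide base that could metalate the ring-B C–H flanked by two bromines.

Step 7
Reactants: 11 3-[2-(benzyloxy)-3,4,6-tribromophenoxy]-2-(tert-butyldimethylsilyloxy)cyclopenta-1,3-diene; 12 bromoform
Product: 15 2-[2-(benzyloxy)-3,4,6-tribromophenoxy]-6-bromophenol, via dibromocyclopropane 13 (not isolated), via aryl silyl ether 14 (not isolated)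
Conditions: CHBr3 (excess), KOtBu (added last, slowly), pentane/toluene, −30 °C → rt; filter, concentrate; then KHF2, MeOH, rt
Reagents that add atoms: bromoform (compound 12), BrC(Br)Br
Why: Proposed new method: dibromocarbene, released by α-elimination from the tribromomethyl anion, should add as a singlet in a concerted [2+1] cheletropic step to the silyl enol ether double bond of 11, closing the three-membered ring of 13 and forming the future C2′–C3′ and C3′–C4′ bonds. The six-membered ring is not closed by cyclisation but arises by ring enlargement: thermally allowed disrotatory opening of the ring-fusion bond with departure of the endo bromide, pushed by the silyloxy lone pair, gives an arenium-type cation with its sp3 CH2 at C5′, and loss of that proton to the second equivalent of KOtBu should deliver aryl silyl ether 14, which KHF2 cleaves to phenol 15. The closest known reactions are the dihalocarbene ring expansion of cyclic silyl enol ethers to 2-halo enones and the conversion of cyclopentadiene or indene into a halobenzene or 2-halonaphthalene by a dihalocarbene; the present substrate merges the two and already carries the oxidation level of the arene. The two stereocentres of 13 are held cis by the ring fusion, are racemic and vanish on opening, so no stereocentre has to be controlled. The step needs site selectivity between the two enol ether double bonds, which the substrate supplies because the silyloxy group is the stronger donor, whereas the lone pairs of the other oxygen are drawn into the tribrominated ring, whose two ortho substituents also shield that alkene. It also needs the diene to keep its double-bond positions, which is secured by using it cold and at once (slow 1,5-hydrogen shift) and by adding the base last to an excess of bromoform, the strongest C–H acid present.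

Step 8
Reactants: 15 2-[2-(benzyloxy)-3,4,6-tribromophenoxy]-6-bromophenol
Product: 16 2-[2-(benzyloxy)-3,4,6-tribromophenoxy]-4,6-dibromophenol
Conditions: NBS (1.0 equiv), MeCN, −20 → 0 °C
Reagents that add atoms: N-bromosuccinimide (NBS), O=C1CCC(=O)N1Br
Why: Electrophilic aromatic bromination para to the free hydroxyl of ring A (C5′), the only open position it activates since both ortho carbons are substituted, while ring B carries three bromines and a capped oxygen.

Step 9
Reactants: 16 2-[2-(benzyloxy)-3,4,6-tribromophenoxy]-4,6-dibromophenol
Product: 17 1-(benzyloxy)-2,3,5-tribromo-6-(3,5-dibromo-2-methoxyphenoxy)benzene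
Conditions: MeI, K2CO3, DMF, rt
Reagents that add atoms: iodomethane, CI
Why: Williamson O-methylation (SN2 on iodomethane) of the only free, acidic phenol, the ring-B oxygen being held as its benzyl ether.

Step 10
Reactants: 17 1-(benzyloxy)-2,3,5-tribromo-6-(3,5-dibromo-2-methoxyphenoxy)benzene
Product: 18 2,3,5-tribromo-6-(3,5-dibromo-2-methoxyphenoxy)phenol (CNP0282108.0)
Conditions: BCl3, C6HMe5, CH2Cl2, −78 °C; then H2O
Reagents that add atoms: none
Why: Lewis acid-mediated debenzylation, in which BCl3 activates the benzyl ether of the good tribromophenoxide leaving group and pentamethylbenzene takes up the benzyl cation by Friedel–Crafts alkylation, is known to spare aryl methyl ethers and aryl bromides at low temperature.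

**Compound list**

1 | 3-bromo-2-hydroxybenzaldehyde | O=Cc1cccc(Br)c1O | starting material
2 | 2-(benzyloxy)-3-bromobenzaldehyde | O=Cc1cccc(Br)c1OCc1ccccc1 | intermediate
3 | 2-(benzyloxy)-3-bromophenyl formate | O=COc1cccc(Br)c1OCc1ccccc1 | intermediate
4 | 2-(benzyloxy)-3-bromophenol | Oc1cccc(Br)c1OCc1ccccc1 | intermediate
5 | 2-(benzyloxy)-3,4-dibromophenol | Oc1ccc(Br)c(Br)c1OCc1ccccc1 | intermediate
6 | 2-(benzyloxy)-3,4,6-tribromophenol | Oc1c(Br)cc(Br)c(Br)c1OCc1ccccc1 | intermediate
7 | cyclopent-2-en-1-one | O=C1C=CCC1 | starting material
8 | 2,3-epoxycyclopentan-1-one (6-oxabicyclo[3.1.0]hexan-2-one), racemic | O=C1CC[C@@H]2O[C@H]12 | intermediate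
9 | trans-2-[2-(benzyloxy)-3,4,6-tribromophenoxy]-3-hydroxycyclopentan-1-one, racemic | O=C1CC[C@@H](O)[C@@H]1Oc1c(Br)cc(Br)c(Br)c1OCc1ccccc1 | intermediate
10 | 2-[2-(benzyloxy)-3,4,6-tribromophenoxy]cyclopent-2-en-1-one | O=C1CCC=C1Oc1c(Br)cc(Br)c(Br)c1OCc1ccccc1 | intermediate
11 | 3-[2-(benzyloxy)-3,4,6-tribromophenoxy]-2-(tert-butyldimethylsilyloxy)cyclopenta-1,3-diene | CC(C)(C)[Si](C)(C)OC1=CCC=C1Oc1c(Br)cc(Br)c(Br)c1OCc1ccccc1 | intermediate
12 | bromoform | BrC(Br)Br | starting material
13 | 2-[2-(benzyloxy)-3,4,6-tribromophenoxy]-6,6-dibromo-1-(tert-butyldimethylsilyloxy)bicyclo[3.1.0]hex-2-ene, racemic | CC(C)(C)[Si](C)(C)O[C@@]12C(Oc3c(Br)cc(Br)c(Br)c3OCc3ccccc3)=CC[C@@H]1C2(Br)Br | intermediate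
14 | {2-[2-(benzyloxy)-3,4,6-tribromophenoxy]-6-bromophenoxy}(tert-butyl)dimethylsilane | CC(C)(C)[Si](C)(C)Oc1c(Br)cccc1Oc1c(Br)cc(Br)c(Br)c1OCc1ccccc1 | intermediate
15 | 2-[2-(benzyloxy)-3,4,6-tribromophenoxy]-6-bromophenol | Oc1c(Br)cccc1Oc1c(Br)cc(Br)c(Br)c1OCc1ccccc1 | intermediate
16 | 2-[2-(benzyloxy)-3,4,6-tribromophenoxy]-4,6-dibromophenol | Oc1c(Br)cc(Br)cc1Oc1c(Br)cc(Br)c(Br)c1OCc1ccccc1 | intermediate
17 | 1-(benzyloxy)-2,3,5-tribromo-6-(3,5-dibromo-2-methoxyphenoxy)benzene | COc1c(Br)cc(Br)cc1Oc1c(Br)cc(Br)c(Br)c1OCc1ccccc1 | intermediate
18 | 2,3,5-tribromo-6-(3,5-dibromo-2-methoxyphenoxy)phenol | COc1c(Br)cc(Br)cc1Oc1c(Br)cc(Br)c(Br)c1O | target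

**Step count and risks**

Total: 10 steps. Longest linear sequence: 9 steps (steps 1–3 and 5–10, from 1); the cyclopentenone branch (steps 4–10) is 7 steps.

Steps most likely to fail:

1. Step 7 (new method). The carbene may add to the aryloxy-substituted double bond, or the diene may shift its double bonds (1,5-hydrogen shift or deprotonation by alkoxide) before the carbene arrives; either process would lead to regioisomeric bromophenols. The silyl group may also be lost to alkoxide before cyclopropanation. The fallback builds ring A as a six-membered ring from the start and uses known chemistry only. It sets out from phenol 6, which under the conditions of step 5 should open commercial 2,3-epoxycyclohexanone to the trans-hydroxy ketone F1, which loses water in the flask to give 2-[2-(benzyloxy)-3,4,6-tribromophenoxy]cyclohex-2-en-1-one F2. Dehydrogenation with DDQ in hot dioxane should give 2-[2-(benzyloxy)-3,4,6-tribromophenoxy]phenol F3. Two equivalents of NBS in MeCN should then brominate para and ortho to the hydroxyl, through the 4-bromophenol F4, and the sequence rejoins the route at 16.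

2. Step 5. Base-induced isomerisation and self-condensation of the strained epoxy ketone may outrun attack by the hindered, weakly nucleophilic phenoxide. The fallback joins the rings by nucleophilic aromatic substitution instead. It sets out from 6, which with 2-bromo-6-fluorobenzaldehyde (K2CO3, DMAc, 120 °C) should displace the aldehyde-activated fluoride to give 2-[2-(benzyloxy)-3,4,6-tribromophenoxy]-6-bromobenzaldehyde F5. Baeyer–Villiger oxidation with mCPBA should give the aryl formate F6, and methanolysis (K2CO3, MeOH) returns to the route at 15.

3. Step 10. The Lewis acid may also cleave the twisted, di-ortho-substituted methyl ether. The fallback removes the benzyl group by a radical pathway. It sets out from 17: Wohl–Ziegler bromination of the benzylic C–H (NBS, visible light, CaCO3, PhCF3/H2O, rt) should give the α-bromobenzyl ether F7, which hydrolyses in the flask to benzaldehyde and the phenol, coming back at 18.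

**Further compounds**

F1 | step 7 | trans-2-[2-(benzyloxy)-3,4,6-tribromophenoxy]-3-hydroxycyclohexan-1-one, racemic | O=C1CCC[C@@H](O)[C@@H]1Oc1c(Br)cc(Br)c(Br)c1OCc1ccccc1
F2 | step 7 | 2-[2-(benzyloxy)-3,4,6-tribromophenoxy]cyclohex-2-en-1-one | O=C1CCCC=C1Oc1c(Br)cc(Br)c(Br)c1OCc1ccccc1
F3 | step 7 | 2-[2-(benzyloxy)-3,4,6-tribromophenoxy]phenol | Oc1ccccc1Oc1c(Br)cc(Br)c(Br)c1OCc1ccccc1
F4 | step 7 | 2-[2-(benzyloxy)-3,4,6-tribromophenoxy]-4-bromophenol | Oc1ccc(Br)cc1Oc1c(Br)cc(Br)c(Br)c1OCc1ccccc1
F5 | step 5 | 2-[2-(benzyloxy)-3,4,6-tribromophenoxy]-6-bromobenzaldehyde | O=Cc1c(Br)cccc1Oc1c(Br)cc(Br)c(Br)c1OCc1ccccc1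
F6 | step 5 | 2-[2-(benzyloxy)-3,4,6-tribromophenoxy]-6-bromophenyl formate | O=COc1c(Br)cccc1Oc1c(Br)cc(Br)c(Br)c1OCc1ccccc1
F7 | step 10 | 1-[bromo(phenyl)methoxy]-2,3,5-tribromo-6-(3,5-dibromo-2-methoxyphenoxy)benzene, racemic | COc1c(Br)cc(Br)cc1Oc1c(Br)cc(Br)c(Br)c1OC(Br)c1ccccc1
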